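**Retrosynthetic overview**
- Kanzonol X ⇐ removal of three MOM ethers ⇐ removal of a temporary C2 alkoxy group from a 2-alkoxyisoflavan acetal; C2 is carried at the aldehyde oxidation level and its oxygen holds a chiral auxiliary.
- The acetal ⇐ inverse-electron-demand hetero-Diels–Alder reaction of a ring A ortho-quinone methide with a (Z)-enol ether of the ring B arylacetaldehyde: O1–C2 and C3–C4 form together, ring C closes and C3 is set.
- Enabling feature: in ring C, O1 and C4 sit on the adjacent carbons C8a and C4a of ring A, so O1=C8a–C4a=C4 is a latent 1-oxadiene (ortho-quinone methide); C2–C3, with ring B on C3, is a two-carbon enol-ether dienophile.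
- Both partners come from one aryl iodide, made by ortho-lithiation and iodination of the bis-MOM ether of 2-prenylresorcinol: iodine–magnesium exchange and formylation lead to the ring A half, Negishi coupling with a chiral ynol ether to the ring B half.
- Order of rings: rings A and B are aromatic from resorcinol throughout; ring C is the only ring formed, in the key step.

Key step: step 11

Assumption: the sense of induction by the (1S,2R)-2-phenylcyclohexyl group is taken from the usual shielding model for its s-trans enol ethers; if the other face reacted, the (1R,2S) alcohol would be used in the same sequence.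

**Step 1**
Reactants: 1 resorcinol
Product: 2 1,3-bis(methoxymethoxy)benzene
Conditions: NaH (2.4 equiv), MOMCl (2.4 equiv), DMF, 0 °C → rt
Reagents that add atoms: chloromethyl methyl ether, COCCl
Why: Williamson-type O-alkylation of the bis-phenoxide should proceed cleanly, and the MOM ether is chosen because it directs ortho-lithiation and survives the organometallic, hydride and palladium steps that follow.

**Step 2**
Reactants: 2 1,3-bis(methoxymethoxy)benzene
Product: 4 1,3-bis(methoxymethoxy)-2-(3-methylbut-2-en-1-yl)benzene, via aryllithium 3 (not isolated)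
Conditions: n-BuLi, THF, 0 °C → rt; then CuBr·SMe2 (10 mol %), prenyl bromide, −78 °C → rt
Reagents that add atoms: prenyl bromide (1-bromo-3-methylbut-2-ene), CC(C)=CCBr
Why: Directed ortho-metalation takes place at C2, the position flanked by both MOM ethers, and copper-catalysed allylic substitution of prenyl bromide by aryllithium 3 should give the linear prenyl arene.

**Step 3**
Reactants: 4 1,3-bis(methoxymethoxy)-2-(3-methylbut-2-en-1-yl)benzene
Product: 6 1-iodo-2,4-bis(methoxymethoxy)-3-(3-methylbut-2-en-1-yl)benzene, via aryllithium 5 (not isolated)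
Conditions: n-BuLi, TMEDA, THF, −20 → 0 °C; then ICH2CH2I, −78 °C → rt
Reagents that add atoms: 1,2-diiodoethane, ICCI
Why: A second directed ortho-metalation, kinetically controlled by the MOM group (the two free ortho positions are equivalent by symmetry), gives aryllithium 5, which is iodinated with 1,2-diiodoethane (iodine–lithium exchange with loss of ethene), a reagent that avoids free iodine and so spares the prenyl alkene.

**Step 4**
Reactants: 6 1-iodo-2,4-bis(methoxymethoxy)-3-(3-methylbut-2-en-1-yl)benzene
Product: 8 2,4-bis(methoxymethoxy)-3-(3-methylbut-2-en-1-yl)benzaldehyde, via arylmagnesium chloride 7 (not isolated)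
Conditions: i-PrMgCl·LiCl (1.2 equiv), THF, 0 °C → rt; then DMF (3 equiv), 0 °C → rt; aq. NH4Cl
Reagents that add atoms: N,N-dimethylformamide, CN(C)C=O
Why: Iodine–magnesium exchange with i-PrMgCl·LiCl, assisted by chelation of the ortho MOM ether, gives arylmagnesium chloride 7 only at the iodinated carbon, and its Bouveault formylation with DMF should give the aldehyde, so that the storable iodide 6 serves as the single branch point for both halves.

**Step 5**
Reactants: 8 2,4-bis(methoxymethoxy)-3-(3-methylbut-2-en-1-yl)benzaldehyde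
Product: 9 2-hydroxy-4-(methoxymethoxy)-3-(3-methylbut-2-en-1-yl)benzaldehyde
Conditions: HCl (cat.), MeOH, 0 °C → rt, stopped at mono-deprotection
Reagents that add atoms: none
Why: Acid-catalysed acetal exchange with methanol should remove only the MOM group ortho to the formyl group, because that ether is twisted between two ortho substituents and its departure is assisted by the hydrogen bond of the emerging phenol to the carbonyl oxygen, while the chelated phenol formed is too weakly nucleophilic to add to the prenyl alkene under these mild conditions.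

**Step 6**
Reactants: 9 2-hydroxy-4-(methoxymethoxy)-3-(3-methylbut-2-en-1-yl)benzaldehyde
Product: 10 2-(hydroxymethyl)-5-(methoxymethoxy)-6-(3-methylbut-2-en-1-yl)phenol
Conditions: NaBH4, MeOH–THF, 0 °C; pH 7 buffer work-up
Reagents that add atoms: none
Why: Borohydride reduction of the aldehyde leaves the prenyl alkene and the MOM ether untouched, and a neutral work-up avoids ionisation of the electron-rich salicyl alcohol.

**Step 7**
Reactants: 10 2-(hydroxymethyl)-5-(methoxymethoxy)-6-(3-methylbut-2-en-1-yl)phenol
Product: 11 [2-(acetyloxy)-4-(methoxymethoxy)-3-(3-methylbut-2-en-1-yl)phenyl]methyl acetate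
Conditions: Ac2O (2.5 equiv), Et3N, DMAP (cat.), CH2Cl2, 0 °C → rt
Reagents that add atoms: acetic anhydride, CC(=O)OC(C)=O
Why: DMAP-catalysed acetylation of both hydroxyl groups gives a storable bis-acetate in which the aryl acetate is the trigger and the benzylic acetate the leaving group for the later ortho-quinone methide formation.

**Step 8**
Reactants: 12 (1S,2R)-2-phenylcyclohexan-1-ol (trans)
Product: 14 (1S,2R)-1-{[(E)-1,2-dichloroethenyl]oxy}-2-phenylcyclohexane, via potassium alkoxide 13 (not isolated)
Conditions: KH, THF, 0 °C → rt; then trichloroethylene, −50 °C → rt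
Reagents that add atoms: trichloroethylene, ClC=C(Cl)Cl
Why: The potassium alkoxide 13 adds in anti fashion to dichloroethyne formed in the flask from trichloroethylene, a known route to (E)-1,2-dichlorovinyl ethers of secondary alcohols that does not touch the two stereocentres of the auxiliary.

**Step 9**
Reactants: 14 (1S,2R)-1-{[(E)-1,2-dichloroethenyl]oxy}-2-phenylcyclohexane; 6 1-iodo-2,4-bis(methoxymethoxy)-3-(3-methylbut-2-en-1-yl)benzene
Product: 17 2,4-bis(methoxymethoxy)-3-(3-methylbut-2-en-1-yl)-1-({[(1S,2R)-2-phenylcyclohexyl]oxy}ethynyl)benzene, via lithium alkynyl ether 15 (not isolated), via alkynylzinc chloride 16 (not isolated)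
Conditions: n-BuLi (2.1 equiv), THF, −78 → −40 °C; ZnCl2, −40 → 0 °C; then 6, Pd(PPh3)4 (5 mol %), THF, rt
Reagents that add atoms: none
Why: Two equivalents of n-BuLi convert the dichlorovinyl ether by elimination and chlorine–lithium exchange into lithium alkynyl ether 15, and after transmetalation to zinc a Negishi coupling with aryl iodide 6 on zerovalent palladium should give the aryl ynol ether at room temperature, below the temperature at which secondary-alkyl ynol ethers fragment.

**Step 10**
Reactants: 17 2,4-bis(methoxymethoxy)-3-(3-methylbut-2-en-1-yl)-1-({[(1S,2R)-2-phenylcyclohexyl]oxy}ethynyl)benzene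
Product: 18 2,4-bis(methoxymethoxy)-3-(3-methylbut-2-en-1-yl)-1-[(Z)-2-{[(1S,2R)-2-phenylcyclohexyl]oxy}ethenyl]benzene
Conditions: H2 (1 atm), Pd/CaCO3 poisoned with Pb(OAc)2 (Lindlar catalyst), quinoline, EtOAc, rt
Reagents that add atoms: none
Why: Lindlar semihydrogenation adds hydrogen syn to the alkyne and should stop at the (Z)-enol ether, the trisubstituted prenyl alkenes being inert to the poisoned catalyst.

**Step 11**
Reactants: 11 [2-(acetyloxy)-4-(methoxymethoxy)-3-(3-methylbut-2-en-1-yl)phenyl]methyl acetate; 18 2,4-bis(methoxymethoxy)-3-(3-methylbut-2-en-1-yl)-1-[(Z)-2-{[(1S,2R)-2-phenylcyclohexyl]oxy}ethenyl]benzene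
Product: 21 (2R,3R)-3-[2,4-bis(methoxymethoxy)-3-(3-methylbut-2-en-1-yl)phenyl]-7-(methoxymethoxy)-8-(3-methylbut-2-en-1-yl)-2-{[(1S,2R)-2-phenylcyclohexyl]oxy}-3,4-dihydro-2H-chromene (2,3-cis), via magnesium phenoxide 19 (not isolated), via ortho-quinone methide 20 (not isolated)
Conditions: 18 (1.5 equiv), i-PrMgCl (2.0 equiv), toluene, −78 °C → rt
Reagents that add atoms: none
Why: i-PrMgCl cleaves the aryl acetate of 11 at −78 °C to magnesium phenoxide 19, which on warming expels the benzylic acetate (1,4-elimination) and releases ortho-quinone methide 20 slowly and at low concentration beside enol ether 18, so that the electron-poor 1-oxadiene O1=C8a–C4a=C4 and the electron-rich alkene combine in an inverse-electron-demand hetero-Diels–Alder reaction. The closest known reaction types are the low-temperature, Grignard-triggered generation of ortho-quinone methides from ortho-acyloxybenzyl esters or carbonates with diastereoselective [4+2] capture by enol ethers of trans-2-phenylcyclohexanol, and the cycloaddition of ortho-quinone methides with β-aryl enol ethers to 2-alkoxyisoflavans. Ring C is closed by the intermolecular [4+2] cycloaddition itself, driven by rearomatisation of ring A, and polarity fixes the regiochemistry (nucleophilic β-carbon C3 to the methide carbon C4, O1 to the acetal carbon C2). C3 is controlled by the auxiliary: in the s-trans enol ether the phenyl group of the (1S,2R)-2-phenylcyclohexyl unit covers one face of the C=C bond, so C4 should bond to the open face of the (Z)-alkene and give 3R, while C2 follows from suprafacial addition to the (Z)-alkene (2,3-cis, 2R) and is erased in step 12. Because the methide carbon carries no substituent, endo or exo approach does not change the configuration at C3, so the step needs only π-facial selectivity and retention of the (Z)-geometry, the first secured by the auxiliary and the second by the stereospecific cycloaddition of the Lindlar-derived alkene. The prenyl groups are unpolarised alkenes that should not compete with the enol ether, and the MOM ethers are inert to the Grignard reagent.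

**Step 12**
Reactants: 21 (2R,3R)-3-[2,4-bis(methoxymethoxy)-3-(3-methylbut-2-en-1-yl)phenyl]-7-(methoxymethoxy)-8-(3-methylbut-2-en-1-yl)-2-{[(1S,2R)-2-phenylcyclohexyl]oxy}-3,4-dihydro-2H-chromene
Product: 22 (3R)-3-[2,4-bis(methoxymethoxy)-3-(3-methylbut-2-en-1-yl)phenyl]-7-(methoxymethoxy)-8-(3-methylbut-2-en-1-yl)-3,4-dihydro-2H-chromene
Conditions: Et3SiH (5 equiv), TMSOTf (0.2 equiv), CH2Cl2, −78 °C; Et3N quench
Reagents that add atoms: none
Why: The silyl Lewis acid ionises the exocyclic C2–O bond (the more basic alkoxy oxygen of a secondary acetal, far more labile at −78 °C than the formaldehyde-derived MOM acetals) and Et3SiH delivers hydride to C2 (acetal-to-ether reduction), so the O1–C2 bond and the C3 stereocentre are kept and the auxiliary leaves as its silyl ether.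

**Step 13**
Reactants: 22 (3R)-3-[2,4-bis(methoxymethoxy)-3-(3-methylbut-2-en-1-yl)phenyl]-7-(methoxymethoxy)-8-(3-methylbut-2-en-1-yl)-3,4-dihydro-2H-chromene
Product: 23 Kanzonol X, 4-[(3R)-7-hydroxy-8-(3-methylbut-2-en-1-yl)-3,4-dihydro-2H-chromen-3-yl]-2-(3-methylbut-2-en-1-yl)benzene-1,3-diol
Conditions: HCl (ca. 0.5 M), MeOH–THF, rt → 40 °C; NaHCO3 quench
Reagents that add atoms: none
Why: Acid-catalysed acetal exchange with methanol removes the three MOM ethers, a deprotection with precedent on ortho-prenylated phenols when dilute acid and a temperature near ambient are used and the reaction is stopped at conversion, so that cyclisation of the prenyl groups onto the free phenols to 2,2-dimethylchromans is avoided.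

**Compound list**
1 | resorcinol (benzene-1,3-diol) | Oc1cccc(O)c1 | starting material
2 | 1,3-bis(methoxymethoxy)benzene | COCOc1cccc(OCOC)c1 | intermediate
3 | [2,6-bis(methoxymethoxy)phenyl]lithium | [Li]c1c(OCOC)cccc1OCOC | intermediate
4 | 1,3-bis(methoxymethoxy)-2-(3-methylbut-2-en-1-yl)benzene | COCOc1cccc(OCOC)c1CC=C(C)C | intermediate
5 | [2,4-bis(methoxymethoxy)-3-(3-methylbut-2-en-1-yl)phenyl]lithium | [Li]c1ccc(OCOC)c(CC=C(C)C)c1OCOC | intermediate
6 | 1-iodo-2,4-bis(methoxymethoxy)-3-(3-methylbut-2-en-1-yl)benzene | Ic1ccc(OCOC)c(CC=C(C)C)c1OCOC | intermediate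
7 | chloro[2,4-bis(methoxymethoxy)-3-(3-methylbut-2-en-1-yl)phenyl]magnesium | Cl[Mg]c1ccc(OCOC)c(CC=C(C)C)c1OCOC | intermediate
8 | 2,4-bis(methoxymethoxy)-3-(3-methylbut-2-en-1-yl)benzaldehyde | O=Cc1ccc(OCOC)c(CC=C(C)C)c1OCOC | intermediate
9 | 2-hydroxy-4-(methoxymethoxy)-3-(3-methylbut-2-en-1-yl)benzaldehyde | O=Cc1ccc(OCOC)c(CC=C(C)C)c1O | intermediate
10 | 2-(hydroxymethyl)-5-(methoxymethoxy)-6-(3-methylbut-2-en-1-yl)phenol | OCc1ccc(OCOC)c(CC=C(C)C)c1O | intermediate
11 | [2-(acetyloxy)-4-(methoxymethoxy)-3-(3-methylbut-2-en-1-yl)phenyl]methyl acetate | CC(=O)OCc1ccc(OCOC)c(CC=C(C)C)c1OC(C)=O | intermediate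
12 | (1S,2R)-2-phenylcyclohexan-1-ol (trans) | O[C@H]1CCCC[C@@H]1c1ccccc1 | starting material
13 | potassium (1S,2R)-2-phenylcyclohexan-1-olate | [K+].[O-][C@H]1CCCC[C@@H]1c1ccccc1 | intermediate
14 | (1S,2R)-1-{[(E)-1,2-dichloroethenyl]oxy}-2-phenylcyclohexane | Cl/C=C(/Cl)O[C@H]1CCCC[C@@H]1c1ccccc1 | intermediate
15 | lithium alkynyl ether, (1S,2R)-1-[(lithioethynyl)oxy]-2-phenylcyclohexane | [Li]C#CO[C@H]1CCCC[C@@H]1c1ccccc1 | intermediate
16 | chloro({[(1S,2R)-2-phenylcyclohexyl]oxy}ethynyl)zinc | Cl[Zn]C#CO[C@H]1CCCC[C@@H]1c1ccccc1 | intermediate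
17 | 2,4-bis(methoxymethoxy)-3-(3-methylbut-2-en-1-yl)-1-({[(1S,2R)-2-phenylcyclohexyl]oxy}ethynyl)benzene | COCOc1ccc(C#CO[C@H]2CCCC[C@@H]2c2ccccc2)c(OCOC)c1CC=C(C)C | intermediate
18 | 2,4-bis(methoxymethoxy)-3-(3-methylbut-2-en-1-yl)-1-[(Z)-2-{[(1S,2R)-2-phenylcyclohexyl]oxy}ethenyl]benzene | COCOc1ccc(/C=C\O[C@H]2CCCC[C@@H]2c2ccccc2)c(OCOC)c1CC=C(C)C | intermediate
19 | chloromagnesium 2-(acetoxymethyl)-5-(methoxymethoxy)-6-(3-methylbut-2-en-1-yl)phenoxide | CC(=O)OCc1ccc(OCOC)c(CC=C(C)C)c1O[Mg]Cl | intermediate
20 | ortho-quinone methide, 3-(methoxymethoxy)-6-methylidene-2-(3-methylbut-2-en-1-yl)cyclohexa-2,4-dien-1-one | C=C1C=CC(OCOC)=C(CC=C(C)C)C1=O | intermediate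
21 | (2R,3R)-3-[2,4-bis(methoxymethoxy)-3-(3-methylbut-2-en-1-yl)phenyl]-7-(methoxymethoxy)-8-(3-methylbut-2-en-1-yl)-2-{[(1S,2R)-2-phenylcyclohexyl]oxy}-3,4-dihydro-2H-chromene (2,3-cis) | COCOc1ccc2c(c1CC=C(C)C)O[C@@H](O[C@H]3CCCC[C@@H]3c3ccccc3)[C@H](C2)c1ccc(OCOC)c(CC=C(C)C)c1OCOC | intermediate
22 | (3R)-3-[2,4-bis(methoxymethoxy)-3-(3-methylbut-2-en-1-yl)phenyl]-7-(methoxymethoxy)-8-(3-methylbut-2-en-1-yl)-3,4-dihydro-2H-chromene | COCOc1ccc2c(c1CC=C(C)C)OC[C@H](C2)c1ccc(OCOC)c(CC=C(C)C)c1OCOC | intermediate
23 | Kanzonol X, 4-[(3R)-7-hydroxy-8-(3-methylbut-2-en-1-yl)-3,4-dihydro-2H-chromen-3-yl]-2-(3-methylbut-2-en-1-yl)benzene-1,3-diol | CC(C)=CCc1c(O)ccc([C@@H]2COc3c(ccc(O)c3CC=C(C)C)C2)c1O | target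

Total step count: 13
Longest linear sequence: 10 steps (steps 1, 2, 3, 4, 5, 6, 7, 11, 12, 13)

**Steps most likely to fail**

Step 11. The auxiliary may discriminate the two faces of the hindered (Z)-β-aryl enol ether only weakly, or capture of the quinone methide may be so slow that it oligomerises. The fallback replaces auxiliary control by enamine catalysis; it sets out from 18 and 10 and comes back at 22. Enol ether 18 would be hydrolysed (oxalic acid, wet THF, 0 °C, alcohol 12 recovered) to [2,4-bis(methoxymethoxy)-3-(3-methylbut-2-en-1-yl)phenyl]acetaldehyde F1. Diol 10 would be treated with p-toluenesulfinic acid (CH2Cl2, rt) to give the base-triggered quinone methide precursor 5-(methoxymethoxy)-6-(3-methylbut-2-en-1-yl)-2-{[(4-methylphenyl)sulfonyl]methyl}phenol F2. F1 and F2 would be combined with α,α-diphenylprolinol trimethylsilyl ether (20 mol %; the enantiomer is chosen by the usual shielding model so that the open enamine face leads to 3R, assumed here to be the (R)-catalyst) and NaHCO3 in CHCl3 at rt. The (E)-enamine of F1 should add through its open face to the quinone methide released from F2, and the phenol should close onto the iminium carbon, giving after hydrolysis the lactol (3R)-3-[2,4-bis(methoxymethoxy)-3-(3-methylbut-2-en-1-yl)phenyl]-7-(methoxymethoxy)-8-(3-methylbut-2-en-1-yl)-3,4-dihydro-2H-chromen-2-ol F3 (mixture at C2). F3 would be reduced at once with Et3SiH and TMSOTf (CH2Cl2, −78 °C) to 22.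

Step 12. The silyl Lewis acid may also ionise the MOM acetals or the prenyl alkenes, the endocyclic C2–O1 bond may break in place of the exocyclic one, or the C2 cation may lose the C3 proton to the achiral 4H-chromene, which would erode the enantiomeric purity. The fallback replaces ionic deoxygenation by hydrolysis, reduction and re-closure of the ether; it sets out from 21 and comes back at 22. Acetal 21 would be hydrolysed under mild acid (PPTS, acetone–H2O, 40 °C, alcohol 12 recovered) to the lactol (3R)-3-[2,4-bis(methoxymethoxy)-3-(3-methylbut-2-en-1-yl)phenyl]-7-(methoxymethoxy)-8-(3-methylbut-2-en-1-yl)-3,4-dihydro-2H-chromen-2-ol F3, the same compound as in the fallback for step 11. Reduction with NaBH4 (MeOH, 0 °C) through the open hydroxy aldehyde would give (2R)-2-[2,4-bis(methoxymethoxy)-3-(3-methylbut-2-en-1-yl)phenyl]-3-[2-hydroxy-4-(methoxymethoxy)-3-(3-methylbut-2-en-1-yl)phenyl]propan-1-ol F4. Mitsunobu cyclisation (PPh3, DIAD, THF, 0 °C) of the phenol onto the primary alcohol would then give 22, with C3 untouched.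

Step 9. The lithium alkynyl ether or ynol ether 17 may decompose (fragmentation with loss of the auxiliary as an alkene, hydration), and oxidative addition of the hindered, electron-rich iodide may be sluggish. The fallback builds the enol ether by olefination and C–O coupling; it sets out from 8 and 12 and comes back at 18. Stork–Zhao olefination of aldehyde 8 ((iodomethyl)triphenylphosphonium iodide, NaN(SiMe3)2, THF–DMPU, −78 °C) would give 1-[(Z)-2-iodoethenyl]-2,4-bis(methoxymethoxy)-3-(3-methylbut-2-en-1-yl)benzene F5. Copper-catalysed C–O coupling of F5 with alcohol 12 (CuI, 3,4,7,8-tetramethyl-1,10-phenanthroline, Cs2CO3, toluene, 80 °C), which keeps the alkene geometry, would give 18 directly; steps 8 to 10 would then not be needed and both halves would come from aldehyde 8.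

**Further compounds**
F1 | step 11 | [2,4-bis(methoxymethoxy)-3-(3-methylbut-2-en-1-yl)phenyl]acetaldehyde | O=CCc1ccc(OCOC)c(CC=C(C)C)c1OCOC
F2 | step 11 | 5-(methoxymethoxy)-6-(3-methylbut-2-en-1-yl)-2-{[(4-methylphenyl)sulfonyl]methyl}phenol | Cc1ccc(cc1)S(=O)(=O)Cc1ccc(OCOC)c(CC=C(C)C)c1O
F3 | step 11 | (3R)-3-[2,4-bis(methoxymethoxy)-3-(3-methylbut-2-en-1-yl)phenyl]-7-(methoxymethoxy)-8-(3-methylbut-2-en-1-yl)-3,4-dihydro-2H-chromen-2-ol (mixture at C2) | COCOc1ccc2c(c1CC=C(C)C)OC(O)[C@H](C2)c1ccc(OCOC)c(CC=C(C)C)c1OCOC
F4 | step 12 | (2R)-2-[2,4-bis(methoxymethoxy)-3-(3-methylbut-2-en-1-yl)phenyl]-3-[2-hydroxy-4-(methoxymethoxy)-3-(3-methylbut-2-en-1-yl)phenyl]propan-1-ol | COCOc1ccc(C[C@@H](CO)c2ccc(OCOC)c(CC=C(C)C)c2OCOC)c(O)c1CC=C(C)C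
F5 | step 9 | 1-[(Z)-2-iodoethenyl]-2,4-bis(methoxymethoxy)-3-(3-methylbut-2-en-1-yl)benzene | COCOc1ccc(/C=C\I)c(OCOC)c1CC=C(C)C
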